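**Retrosynthetic overview**
1. Last operations: global MOM removal, and before it removal of a methoxycarbonyl activating group from C3 (hydrolysis, decarboxylation), which sets C3 trans to C2 under thermodynamic control.
2. Key disconnection C3–C4: an NHC-catalysed intramolecular crossed benzoin reaction (polarity reversal of the A-ring formyl carbon C4, union with the electrophilic C3 keto carbon of an α-keto ester), run as a dynamic kinetic resolution of a racemic, enolising open-chain aryl ether. It closes the pyranone ring C, the only ring made in the route (rings A and B are bought as arenes), and fixes C2 as R.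
3. Enabling feature: C2–H stands between ring B (C1'), the ether oxygen O1 and the C3 carbonyl and is therefore configurationally labile, while the formyl carbon C4 on C4a of ring A is ortho to O1, so that C4 reaches C3 in a 6-exo closure.
4. The open-chain ether comes from O-alkylation of the A-ring salicylaldehyde with a β-chloro-α-keto ester, itself made by Darzens homologation of the B-ring aldehyde with methyl dichloroacetate.
5. Ring B: three successive directed ortho-metalations of resorcinol bis-MOM ether (geranyl, prenyl, CHO). Ring A: bis-MOM protection of 2,4,6-trihydroxybenzaldehyde, O-(1,1-dimethylpropargyl)ation, semihydrogenation, aromatic Claisen rearrangement.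

Key step: step 11

Remark: MOM = methoxymethyl, prenyl = 3-methylbut-2-en-1-yl, geranyl = (2E)-3,7-dimethylocta-2,6-dien-1-yl; the enantiomer of the aminoindanol triazolium that delivers the 2R chromanone in step 11 is fixed in a first experiment (both are commercial).

**Step 1**
Reactants: 1 resorcinol
Product: 2 1,3-bis(methoxymethoxy)benzene
Conditions: NaH, MOMCl, DMF, 0 °C → rt
Reagents that add atoms: chloromethyl methyl ether (MOMCl), COCCl
Why: Williamson-type O-alkylation of the bis-phenoxide installs two MOM ethers that serve later as ortho-directing groups.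

**Step 2**
Reactants: 2 1,3-bis(methoxymethoxy)benzene; 3 geranyl bromide
Product: 4 2-geranyl-1,3-bis(methoxymethoxy)benzene
Conditions: n-BuLi, THF, 0 °C → rt; CuI (10 mol %), 3, −20 °C → rt
Reagents that add atoms: none
Why: Directed ortho-metalation takes place at C2 between the two OMOM groups, and copper-catalysed SN2 allylation of the aryllithium should keep the E olefin of the geranyl unit.

**Step 3**
Reactants: 4 2-geranyl-1,3-bis(methoxymethoxy)benzene; 5 prenyl bromide
Product: 6 2-geranyl-1,3-bis(methoxymethoxy)-4-prenylbenzene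
Conditions: n-BuLi, TMEDA, THF, −20 → 0 °C; CuI (10 mol %), 5, −20 °C → rt
Reagents that add atoms: none
Why: A second directed ortho-metalation (C4 and C6 are equivalent) followed by allylation; coordination of the base to OMOM at low temperature should favour ring lithiation over deprotonation of the benzylic-allylic CH2.

**Step 4**
Reactants: 6 2-geranyl-1,3-bis(methoxymethoxy)-4-prenylbenzene; 7 N,N-dimethylformamide
Product: 8 3-geranyl-2,4-bis(methoxymethoxy)-5-prenylbenzaldehyde
Conditions: n-BuLi, TMEDA, THF, −40 → 0 °C; 7, −40 °C → rt; H2O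
Reagents that add atoms: none
Why: The third directed ortho-metalation can only occur at the one remaining position ortho to an OMOM group, and formylation of the aryllithium with DMF (Bouveault-type) gives the aldehyde whose carbon becomes C2.

**Step 5**
Reactants: 8 3-geranyl-2,4-bis(methoxymethoxy)-5-prenylbenzaldehyde; 9 methyl dichloroacetate
Product: 11 methyl 3-chloro-3-[3-geranyl-2,4-bis(methoxymethoxy)-5-prenylphenyl]-2-oxopropanoate, via α-chloroglycidic ester 10 (not isolated)
Conditions: 9, KOt-Bu, THF, −78 → 0 °C; crude product used at once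
Reagents that add atoms: none
Why: Darzens condensation gives the α-chloro epoxide, which opens at the benzylic C–O bond (assisted by the donor ring) and collapses to the ketone with transfer of chloride to the benzylic carbon, the known route from aryl aldehydes to 3-aryl-3-chloro-2-oxopropanoates.

**Step 6**
Reactants: 12 2,4,6-trihydroxybenzaldehyde
Product: 13 2-hydroxy-4,6-bis(methoxymethoxy)benzaldehyde
Conditions: MOMCl (2.1 equiv), K2CO3, acetone, 0 °C → rt
Reagents that add atoms: chloromethyl methyl ether (MOMCl), COCCl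
Why: Selective Williamson-type protection: after the 4-OH and one ortho OH have reacted, the remaining ortho OH is locked in a hydrogen bond to the formyl group and stays free.

**Step 7**
Reactants: 13 2-hydroxy-4,6-bis(methoxymethoxy)benzaldehyde; 14 3-chloro-3-methylbut-1-yne
Product: 15 2-[(2-methylbut-3-yn-2-yl)oxy]-4,6-bis(methoxymethoxy)benzaldehyde
Conditions: 14, DBU, CuCl2·2H2O (1 mol %), MeCN, 0 °C → rt
Reagents that add atoms: none
Why: Copper-catalysed propargylic etherification: the copper acetylide ionises to an allenylidene-type electrophile that the phenoxide, freed from its hydrogen bond by DBU, captures at the tertiary carbon.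

**Step 8**
Reactants: 15 2-[(2-methylbut-3-yn-2-yl)oxy]-4,6-bis(methoxymethoxy)benzaldehyde
Product: 16 2-[(2-methylbut-3-en-2-yl)oxy]-4,6-bis(methoxymethoxy)benzaldehyde
Conditions: H2 (1 atm), Pb-poisoned Pd/CaCO3 (Lindlar catalyst), quinoline, EtOAc, rt
Reagents that add atoms: none
Why: Lindlar semihydrogenation of the terminal alkyne stops at the alkene and leaves the formyl group and the aryl acetals untouched.

**Step 9**
Reactants: 16 2-[(2-methylbut-3-en-2-yl)oxy]-4,6-bis(methoxymethoxy)benzaldehyde
Product: 18 2-hydroxy-4,6-bis(methoxymethoxy)-3-prenylbenzaldehyde, via ortho-dienone 17 (not isolated)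
Conditions: PhNEt2, 120 °C
Reagents that add atoms: none
Why: Aromatic Claisen rearrangement: the [3,3] shift delivers the allyl terminus to C3, the only ortho position bearing hydrogen, with allylic inversion to the linear prenyl group, and tautomerisation returns the phenol next to the prenyl group, exactly the oxygen that becomes O1.

**Step 10**
Reactants: 18 2-hydroxy-4,6-bis(methoxymethoxy)-3-prenylbenzaldehyde; 11 methyl 3-chloro-3-[3-geranyl-2,4-bis(methoxymethoxy)-5-prenylphenyl]-2-oxopropanoate
Product: 19 methyl 3-[2-formyl-3,5-bis(methoxymethoxy)-6-prenylphenoxy]-3-[3-geranyl-2,4-bis(methoxymethoxy)-5-prenylphenyl]-2-oxopropanoate (racemic; keto/enol mixture)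
Conditions: K2CO3, DMF, 0 °C → rt; aq NaH2PO4
Reagents that add atoms: none
Why: Williamson ether synthesis at an α-keto benzylic chloride, a strongly SN2-activated electrophile, forms the O1–C2 bond; the configuration at C2 is of no concern because it is labile.

**Step 11**
Reactants: 19 methyl 3-[2-formyl-3,5-bis(methoxymethoxy)-6-prenylphenoxy]-3-[3-geranyl-2,4-bis(methoxymethoxy)-5-prenylphenyl]-2-oxopropanoate
Product: 20 methyl (2R,3R)-2-[3-geranyl-2,4-bis(methoxymethoxy)-5-prenylphenyl]-3-hydroxy-5,7-bis(methoxymethoxy)-4-oxo-8-prenylchromane-3-carboxylate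
Conditions: cis-2-(pentafluorophenyl)-5a,10b-dihydro-4H,6H-indeno[2,1-b][1,2,4]triazolo[4,3-d][1,4]oxazin-2-ium tetrafluoroborate (15 mol %; precatalyst enantiomer chosen for the 2R product), i-Pr2NEt (30 mol %), 4 Å MS, toluene, Ar, 25 → 40 °C
Reagents that add atoms: none
Why: The triazolylidene adds to the A-ring formyl group, the only carbonyl of 19 that carries a hydrogen, proton transfer gives the Breslow intermediate (an acyl anion equivalent at C4), and this adds to the C3 keto group before the carbene is expelled from the C4 alkoxide. This is the NHC-catalysed intramolecular crossed aldehyde–ketone benzoin reaction by which 3-hydroxychroman-4-ones are made from 2-(2-oxoalkoxy)benzaldehydes, run as a dynamic kinetic resolution in the way established for keto aldehydes with a stereolabile centre next to the acceptor ketone and for β-stereogenic α-keto esters. The pyranone ring (O1, C2, C3, C4, C4a, C8a) closes 6-exo-trig by attack of C4 on the C3 carbonyl. C2 is selected, not created: because C2–H is benzylic to ring B, geminal to O1 and α to the 1,2-dicarbonyl, the enantiomers of 19 and its E and Z enols interconvert under the amine much faster than they cyclise, and the aminoindanol backbone of the catalyst should admit only the epimer that places ring B pseudo-equatorial in the chair-like transition state, giving 2R. The new carbinol centre C3 is set by the catalyst-controlled face of the ketone, organised by the O–H···O=C hydrogen bond of the Breslow intermediate, and is drawn with the hydroxyl anti to ring B; its configuration is of no consequence because C3 is planarised in step 12. The step needs acyl anion formation at C4 only, and the methoxycarbonyl group on C3 secures it, since a ketone cannot form a Breslow intermediate and so no carbanion arises β to the A-ring aryloxide on C2 (no E1cB loss of the phenoxide), while the same group raises the electrophilicity of C3 and the acidity of C2–H; an aldol adduct of the enol with the hindered, electron-rich formyl group would only be a reversible reservoir.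

**Step 12**
Reactants: 20 methyl (2R,3R)-2-[3-geranyl-2,4-bis(methoxymethoxy)-5-prenylphenyl]-3-hydroxy-5,7-bis(methoxymethoxy)-4-oxo-8-prenylchromane-3-carboxylate
Product: 23 (2R,3R)-2-[3-geranyl-2,4-bis(methoxymethoxy)-5-prenylphenyl]-3-hydroxy-5,7-bis(methoxymethoxy)-8-prenylchroman-4-one, via β-keto acid 21 (not isolated), via enediol 22 (not isolated)
Conditions: LiOH·H2O, THF/H2O (degassed), 0 °C; AcOH to pH 5, 45 °C, Ar
Reagents that add atoms: none
Why: Saponification (C2 is safe under hydroxide because C3 carries no hydrogen), decarboxylation of the β-keto acid on mild acidification and ketonisation of the enediol in the acetate buffer should set C3 under thermodynamic control as the 2,3-trans (3R) epimer, with both substituents equatorial and the 3-OH hydrogen-bonded to C4=O, relayed from the fixed 2R centre.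

**Step 13**
Reactants: 23 (2R,3R)-2-[3-geranyl-2,4-bis(methoxymethoxy)-5-prenylphenyl]-3-hydroxy-5,7-bis(methoxymethoxy)-8-prenylchroman-4-one
Product: 24 (2R,3R)-2-(3-geranyl-2,4-dihydroxy-5-prenylphenyl)-3,5,7-trihydroxy-8-prenylchroman-4-one (CNP0149909.1)
Conditions: 3 M aq HCl, MeOH/THF, 40 °C, Ar
Reagents that add atoms: none
Why: Acid-catalysed acetal methanolysis removes the four aryl MOM groups under the mild conditions usual for prenylated flavonoids, kept at 40 °C to avoid chroman formation from the ortho-prenyl phenols and ionisation at C2, and any 2,3-cis epimer carried over can still converge on trans by acid-catalysed enolisation at C3.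

**Compound list**
1 | resorcinol | Oc1cccc(O)c1 | starting material
2 | 1,3-bis(methoxymethoxy)benzene | COCOc1cccc(OCOC)c1 | intermediate
3 | geranyl bromide, (2E)-1-bromo-3,7-dimethylocta-2,6-diene | CC(C)=CCC/C(C)=C/CBr | starting material
4 | 2-geranyl-1,3-bis(methoxymethoxy)benzene | CC(C)=CCC/C(C)=C/Cc1c(OCOC)cccc1OCOC | intermediate
5 | prenyl bromide, 1-bromo-3-methylbut-2-ene | CC(C)=CCBr | starting material
6 | 2-geranyl-1,3-bis(methoxymethoxy)-4-prenylbenzene | CC(C)=CCC/C(C)=C/Cc1c(OCOC)ccc(CC=C(C)C)c1OCOC | intermediate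
7 | N,N-dimethylformamide | CN(C)C=O | starting material
8 | 3-geranyl-2,4-bis(methoxymethoxy)-5-prenylbenzaldehyde | CC(C)=CCC/C(C)=C/Cc1c(OCOC)c(C=O)cc(CC=C(C)C)c1OCOC | intermediate
9 | methyl dichloroacetate | COC(=O)C(Cl)Cl | starting material
10 | methyl 2-chloro-3-[3-geranyl-2,4-bis(methoxymethoxy)-5-prenylphenyl]oxirane-2-carboxylate (racemic, not isolated) | CC(C)=CCC/C(C)=C/Cc1c(OCOC)c(C2OC2(Cl)C(=O)OC)cc(CC=C(C)C)c1OCOC | intermediate
11 | methyl 3-chloro-3-[3-geranyl-2,4-bis(methoxymethoxy)-5-prenylphenyl]-2-oxopropanoate (racemic) | CC(C)=CCC/C(C)=C/Cc1c(OCOC)c(C(Cl)C(=O)C(=O)OC)cc(CC=C(C)C)c1OCOC | intermediate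
12 | 2,4,6-trihydroxybenzaldehyde | O=Cc1c(O)cc(O)cc1O | starting material
13 | 2-hydroxy-4,6-bis(methoxymethoxy)benzaldehyde | O=Cc1c(O)cc(OCOC)cc1OCOC | intermediate
14 | 3-chloro-3-methylbut-1-yne | CC(C)(Cl)C#C | starting material
15 | 2-[(2-methylbut-3-yn-2-yl)oxy]-4,6-bis(methoxymethoxy)benzaldehyde | O=Cc1c(OC(C)(C)C#C)cc(OCOC)cc1OCOC | intermediate
16 | 2-[(2-methylbut-3-en-2-yl)oxy]-4,6-bis(methoxymethoxy)benzaldehyde | O=Cc1c(OC(C)(C)C=C)cc(OCOC)cc1OCOC | intermediate
17 | 2,4-bis(methoxymethoxy)-6-oxo-5-prenylcyclohexa-1,3-diene-1-carbaldehyde (racemic, not isolated) | O=CC1=C(OCOC)C=C(OCOC)C(CC=C(C)C)C1=O | intermediate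
18 | 2-hydroxy-4,6-bis(methoxymethoxy)-3-prenylbenzaldehyde | O=Cc1c(O)c(CC=C(C)C)c(OCOC)cc1OCOC | intermediate
19 | methyl 3-[2-formyl-3,5-bis(methoxymethoxy)-6-prenylphenoxy]-3-[3-geranyl-2,4-bis(methoxymethoxy)-5-prenylphenyl]-2-oxopropanoate (racemic, keto form shown) | CC(C)=CCC/C(C)=C/Cc1c(OCOC)c(C(Oc2c(CC=C(C)C)c(OCOC)cc(OCOC)c2C=O)C(=O)C(=O)OC)cc(CC=C(C)C)c1OCOC | intermediate
20 | methyl (2R,3R)-2-[3-geranyl-2,4-bis(methoxymethoxy)-5-prenylphenyl]-3-hydroxy-5,7-bis(methoxymethoxy)-4-oxo-8-prenylchromane-3-carboxylate | CC(C)=CCC/C(C)=C/Cc1c(OCOC)c([C@H]2Oc3c(CC=C(C)C)c(OCOC)cc(OCOC)c3C(=O)[C@@]2(O)C(=O)OC)cc(CC=C(C)C)c1OCOC | intermediate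
21 | (2R,3R)-2-[3-geranyl-2,4-bis(methoxymethoxy)-5-prenylphenyl]-3-hydroxy-5,7-bis(methoxymethoxy)-4-oxo-8-prenylchromane-3-carboxylic acid (not isolated) | CC(C)=CCC/C(C)=C/Cc1c(OCOC)c([C@H]2Oc3c(CC=C(C)C)c(OCOC)cc(OCOC)c3C(=O)[C@@]2(O)C(=O)O)cc(CC=C(C)C)c1OCOC | intermediate
22 | (2R)-2-[3-geranyl-2,4-bis(methoxymethoxy)-5-prenylphenyl]-5,7-bis(methoxymethoxy)-8-prenyl-2H-chromene-3,4-diol (not isolated) | CC(C)=CCC/C(C)=C/Cc1c(OCOC)c([C@H]2Oc3c(CC=C(C)C)c(OCOC)cc(OCOC)c3C(O)=C2O)cc(CC=C(C)C)c1OCOC | intermediate
23 | (2R,3R)-2-[3-geranyl-2,4-bis(methoxymethoxy)-5-prenylphenyl]-3-hydroxy-5,7-bis(methoxymethoxy)-8-prenylchroman-4-one | CC(C)=CCC/C(C)=C/Cc1c(OCOC)c([C@H]2Oc3c(CC=C(C)C)c(OCOC)cc(OCOC)c3C(=O)[C@@H]2O)cc(CC=C(C)C)c1OCOC | intermediate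
24 | (2R,3R)-2-(3-geranyl-2,4-dihydroxy-5-prenylphenyl)-3,5,7-trihydroxy-8-prenylchroman-4-one (CNP0149909.1) | CC(C)=CCC/C(C)=C/Cc1c(O)c(CC=C(C)C)cc([C@H]2Oc3c(CC=C(C)C)c(O)cc(O)c3C(=O)[C@@H]2O)c1O | target

**Totals and risks**
Total step count: 13. Longest linear sequence: 9 steps (steps 1–5 and 10–13, from resorcinol).

Steps most likely to fail:

Step 11. The two rapidly interconverting C2 epimers may be poorly discriminated in the carbene-bound transition state (low enantio- and diastereoselection), and carbene addition to the doubly ortho-oxygenated formyl group may be slow. The fallback gives up catalyst control and replaces it by resolution. It sets out from 19, which is cyclised with the small, strongly nucleophilic achiral carbene from 3-benzyl-5-(2-hydroxyethyl)-4-methylthiazolium chloride and Et3N in THF at 60 °C to give racemic methyl 3-hydroxy-4-oxochromane-3-carboxylate F1. The conditions of step 12 should convert this into the racemic trans tetra-MOM dihydroflavonol F2, whose enantiomers are separated by preparative chromatography on an amylose tris(3,5-dimethylphenylcarbamate) phase. The (2R,3R) enantiomer is 23, where the route is rejoined.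

Step 10. The doubly donor-activated benzylic chloride may ionise, with attack through carbon of the phloroglucinol-type phenoxide or solvolysis, and the keto ester enolate may capture the formyl group in an aldol reaction under the carbonate base. The fallback forms the ether by epoxide opening and reveals the keto ester under neutral oxidation. It sets out from 8, which in a Darzens condensation with methyl chloroacetate (NaOMe, THF/MeOH, −10 °C → rt) gives the racemic trans methyl 3-arylglycidate F3. The caesium phenoxide of 18 (Cs2CO3, DMF, 50 °C) should open the epoxide at the benzylic carbon to the racemic methyl 3-aryloxy-2-hydroxy-3-arylpropanoate F4, obtained as a diastereomer mixture that is of no concern. Oxidation with Dess–Martin periodinane (NaHCO3, CH2Cl2) returns to the route at 19.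

Step 12. Under hydroxide the tertiary alkoxide may undergo an α-ketol shift with ring contraction or cleavage of the C3–C4 bond, and after decarboxylation residual base may open the ring at C2. The fallback changes the activating group to an allyl ester that is removed by palladium under neutral conditions. It sets out from 8, which is condensed as in step 5 with allyl dichloroacetate F5 (from dichloroacetyl chloride and allyl alcohol, pyridine, CH2Cl2) to give the allyl 3-chloro-2-oxopropanoate F6. Etherification with 18 as in step 10 gives the allyl keto ester ether F7, and the conditions of step 11 give the allyl 3-hydroxy-4-oxochromane-3-carboxylate F8. Treatment with Pd(PPh3)4 (5 mol %) and morpholine in THF at rt (Tsuji–Trost deallylation followed by decarboxylation) returns to the route at 23.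

**Further compounds**
F1 | step 11 | methyl rac-2-[3-geranyl-2,4-bis(methoxymethoxy)-5-prenylphenyl]-3-hydroxy-5,7-bis(methoxymethoxy)-4-oxo-8-prenylchromane-3-carboxylate (racemate) | CC(C)=CCC/C(C)=C/Cc1c(OCOC)c(C2Oc3c(CC=C(C)C)c(OCOC)cc(OCOC)c3C(=O)C2(O)C(=O)OC)cc(CC=C(C)C)c1OCOC
F2 | step 11 | rac-(2R*,3R*)-2-[3-geranyl-2,4-bis(methoxymethoxy)-5-prenylphenyl]-3-hydroxy-5,7-bis(methoxymethoxy)-8-prenylchroman-4-one (trans racemate) | CC(C)=CCC/C(C)=C/Cc1c(OCOC)c(C2Oc3c(CC=C(C)C)c(OCOC)cc(OCOC)c3C(=O)C2O)cc(CC=C(C)C)c1OCOC
F3 | step 10 | methyl trans-3-[3-geranyl-2,4-bis(methoxymethoxy)-5-prenylphenyl]oxirane-2-carboxylate (racemate) | CC(C)=CCC/C(C)=C/Cc1c(OCOC)c(C2OC2C(=O)OC)cc(CC=C(C)C)c1OCOC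
F4 | step 10 | methyl 3-[2-formyl-3,5-bis(methoxymethoxy)-6-prenylphenoxy]-3-[3-geranyl-2,4-bis(methoxymethoxy)-5-prenylphenyl]-2-hydroxypropanoate (racemic diastereomer mixture) | CC(C)=CCC/C(C)=C/Cc1c(OCOC)c(C(Oc2c(CC=C(C)C)c(OCOC)cc(OCOC)c2C=O)C(O)C(=O)OC)cc(CC=C(C)C)c1OCOC
F5 | step 12 | allyl dichloroacetate | C=CCOC(=O)C(Cl)Cl
F6 | step 12 | allyl 3-chloro-3-[3-geranyl-2,4-bis(methoxymethoxy)-5-prenylphenyl]-2-oxopropanoate (racemate) | CC(C)=CCC/C(C)=C/Cc1c(OCOC)c(C(Cl)C(=O)C(=O)OCC=C)cc(CC=C(C)C)c1OCOC
F7 | step 12 | allyl 3-[2-formyl-3,5-bis(methoxymethoxy)-6-prenylphenoxy]-3-[3-geranyl-2,4-bis(methoxymethoxy)-5-prenylphenyl]-2-oxopropanoate (racemate) | CC(C)=CCC/C(C)=C/Cc1c(OCOC)c(C(Oc2c(CC=C(C)C)c(OCOC)cc(OCOC)c2C=O)C(=O)C(=O)OCC=C)cc(CC=C(C)C)c1OCOC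
F8 | step 12 | allyl (2R,3R)-2-[3-geranyl-2,4-bis(methoxymethoxy)-5-prenylphenyl]-3-hydroxy-5,7-bis(methoxymethoxy)-4-oxo-8-prenylchromane-3-carboxylate | CC(C)=CCC/C(C)=C/Cc1c(OCOC)c([C@H]2Oc3c(CC=C(C)C)c(OCOC)cc(OCOC)c3C(=O)[C@@]2(O)C(=O)OCC=C)cc(CC=C(C)C)c1OCOC
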